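The earlier runs and the new flask come from a simulation on assumed constants.

Friday's run stops at 20.0 min with E still climbing, so its readings cannot show the highest E in the flask; that has to be reckoned.

common to all: D 0.080 M
- Friday's: X 0.040 M; the very flask that is asked about, followed so far
- Thursday's: X 0.020 M; run made earlier
- flask: X 0.0400 M; time 2.5 h

| run | time / min | E / % |
|---|---|---|
| Friday's | 1.33 | 4 |
| Friday's | 4.00 | 3 |
| Friday's | 6.00 | 3 |
| Friday's | 10.0 | 10 |
| Friday's | 15.0 | 13 |
| Friday's | 20.0 | 15 |
| Thursday's | 20.0 | 13 |
| Thursday's | 40.0 | 18 |
| Thursday's | 50.0 | 19 |
| Thursday's | 80.0 | 19 |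
| Thursday's | 120 | 18 |

(each reading ± 2 percentage points)



- time, not beyond 2.5 h, at which the flask holds most E
- the amount of E, in percent of the D charged, at that time

Take E as the intermediate of two consecutive first-order steps: it rises towards a plateau P with rise constant k and fades with constant f, so cE = P·k/(k−f)·(exp(−ft)−exp(−kt)). Setting the slope to nothing gives the crest time ln(k/f)/(k−f), and there cE = P·exp(−ft).

Friday's readings at 10.0 min and 20.0 min read as k = 0.0693 /min and P = 20.0%. Friday's run shows no fall, so f comes from Thursday's run, where E goes from 19% to 18% between 80.0 min and 120 min: f = 0.00135 /min. The crest time in Friday's flask is then 0.966 h, and the crest, the height P·exp(−ft) at that time, is 18.5%.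

The weak link is P: reckoned from two readings, Friday's P carries a scatter of 11 percentage points, more than that of one reading. Thursday's four readings from 40.0 min to 120 min show the top of E directly, and their mean is 18.5%, with a scatter of 1 point. At 20.0 min, Friday's reading lies 2 points above Thursday's, less than the scatter of that difference, 2.8 points, so these readings do not separate the two runs, and Thursday's mean stands as the firmer support for Friday's crest of 18.5%. By the same two-reading reckoning, Thursday's first two readings give k = 0.0478 /min and P = 21.1%.

The forecast gives 21% at 0.9 h, “followed by a slow decline”, a higher peak than this reckoning.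

    D ⇌ E (K = 2.50, k = 0.0140 /min)
    2 D → G (k = 0.290 /M/min)
    E → Z (k = 0.00360 /min)
    D + X → L (k = 0.670 /M/min)

The flask gives 17.7% at 0.897 h, against the reckoned crest 18.5% at 0.966 h. A neighbour flask holds cX = 0.010 M. A straight line in cX through the values of Thursday's and Friday's runs gives it k = 0.0370 /min and P = 21.7%. With the same f, its crest time is 1.55 h, and its crest comes to 19.1%. The simulated neighbour flask reaches 22.0%, higher than that reckoning, and holds 17.9% of E at its end.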